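## Structural features

The target consists of two six-membered carbocycles joined through a single CH2 carbon. Ring A is aromatic: a 2,4,6-trihydroxyphenyl unit with a butanoyl group between two of its hydroxyls and one unsubstituted ring carbon. Ring B is an enolised 2-acylcyclohexane-1,3,5-trione, numbered here as C1 (carbonyl), C2 (propanoyl-bearing), C3 (C–OH), C4 (CMe2), C5 (C–OH) and C6 (bridge-bearing). Every carbon of ring B is substituted and C4 is quaternary, but it carries two identical methyl groups, so the molecule has no stereocentre and ring B exists as rapidly interconverting enol tautomers. The fragile points are the CH2 link between two electron-rich enol and phenol systems (strong base or strong acid can break or exchange it), the free polyphenol (oxidation), and any non-enolised β-dicarbonyl intermediate (retro-Claisen cleavage by alkoxide). The real difficulty is assembling the fully substituted ring B with its four different neighbours in the correct order while keeping the three-carbon acyl chain on ring B and the four-carbon acyl chain on ring A. The key step uses the quaternary C4: the segment C3–C4–C5–C6 is a β-keto ester that can enolise only at C6, and C1, C2 and the propanoyl group together are the atoms of an acylketene.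

## Logic of the disconnections

19 ⇒ 18. The three aryl O–CH3 bonds of ring A are cut. Free phenols would quench the enolates and the ketene used earlier, so ring A is carried as its tri-ether. The demand on the forward step is an ether cleavage that spares the CH2 bridge and the triketone of ring B.

18 ⇒ 16 + 17. The bond between ring A and the butanoyl carbonyl carbon is cut. The α-CH2 of that ketone would be a second enolisable site in both enolate steps, so the acyl group is added only after ring B exists. The two free carbons of ring A in 16 are equivalent, so no regiochemical question arises. The forward acylation must work on an arene in the presence of the acidic, chelating ring B.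

16 ⇒ 9 + 12. Ring B is opened at C6–C1 and C2–C3. This removes the ring and returns a keto ester with one enolisable carbon (9) and a masked acylketene (12, which releases 14 on heating). Two skeletal bonds and the whole of ring B are made in one operation through 13 and 15. The forward step must achieve C- rather than O-acylation of 13 and close a hindered ester next to the quaternary carbon.

12 ⇒ 10. The CH2–CH3 bond of the ethyl group is cut, which reduces the ketene precursor to a bulk chemical. The forward step is a γ-selective alkylation of the extended enolate 11 with a methyl electrophile.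

9 ⇒ 5 + 6. The bond between the CMe2 carbon and the ketone carbon is cut. The gem-dimethyl group then comes ready-made from 6, so no later C-methylation is needed. The forward step acylates the fully substituted enolate 8 with the activated acid 7, and it must stop at the ketone.

5 ⇒ 4 ⇒ 1 + 2. The saturated side chain is traced back to the alkene 4, whose Cα=Cβ bond is cut to the aldehyde 1 and the two-carbon donor 2 (through 3). Both are simple commercial compounds, and the forward steps are a condensation with decarboxylation followed by an alkene hydrogenation.

## Other disconnections considered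

Alternative 1: The cut is in ring A, at the aryl–C(butanoyl) bond and the neighbouring aryl C–O bond, traced back to an aryne and a nitrile oxide.
- Forward step: CsF would release the aryne from 3,5-dimethoxy-2-(trimethylsilyl)phenyl trifluoromethanesulfonate A1 and the nitrile oxide from N-hydroxybutanimidoyl chloride A2 in one flask. Their [3+2] cycloaddition should give 4,6-dimethoxy-3-propyl-1,2-benzisoxazole A3. Reductive N–O cleavage and imine hydrolysis would later unveil 1-(2-hydroxy-4,6-dimethoxyphenyl)butan-1-one A4.
- In favour: the conditions are mild and the acyl/hydroxyl relationship is fixed by the cycloaddition. The heterocycle also masks the butanoyl group in a non-enolisable form, so ring A could carry its acyl chain through base chemistry. On that point it is better than the chosen plan, which must postpone the acylation to a late Friedel–Crafts step on the bridged compound.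
- Against: it solves only ring A, whose substitution pattern is symmetrical and reachable by direct acylation, and leaves ring B, the quaternary carbon and the bridge untouched. The aliphatic nitrile oxide can dimerise, the regiochemistry on the unsymmetrical aryne rests on aryne distortion alone, and A1 needs several steps. A4 also has two non-equivalent free carbons for the later bridge.
- Comparison: mechanistically the cycloaddition is a well-understood single event and is the more predictable key step. Structurally it builds less of the target, and in step economy it is clearly longer.

Alternative 2: The cut is in ring B, at both bonds of the ring carbonyl carbon (to the bridge-bearing carbon and to the CMe2 carbon) and one further ring bond.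
- Forward step: heating 3-ethoxy-4,4-dimethylcyclobut-2-en-1-one A5 with triisopropyl{[3-(2,4,6-trimethoxyphenyl)prop-1-yn-1-yl]oxy}silane A6 should open the four-membered ring to a vinylketene, add it to the alkyne, and reopen and reclose. The gem-dimethyl carbon prevents aromatisation, so the cascade should stop at 5-ethoxy-6,6-dimethyl-3-(triisopropylsilyloxy)-2-(2,4,6-trimethoxybenzyl)cyclohexa-2,4-dien-1-one A7.
- In favour: it is a neutral, thermal, pericyclic cascade with no enolate and no C/O-acylation question, and the regiochemistry is set by the polarity of the siloxyalkyne. It forms three ring bonds against two and delivers the three ring oxygens differentiated. On mechanistic precedent and bonds formed it is equal or better than the chosen key step.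
- Against: A6 requires a multistep ynolate synthesis and A5 a ketene–alkyne cycloaddition. A7 also lacks the propanoyl group, so enol ether hydrolysis and a separate C-acylation must follow before the same two end-game steps.
- Comparison: the chosen plan installs the propanoyl group in the ring-forming step and uses cheaper fragments. It is therefore shorter, at the price of a less precedented key step.

Alternative 3: The cut is at the two C–CH3 bonds of the quaternary carbon, leading back to a fully aromatic dimer.
- Forward step: NaOMe and iodomethane in methanol would methylate twice the single free ring carbon of the propanoylphloroglucinol half of 1-[3-({2,4,6-tris(benzyloxy)-3-butanoylphenyl}methyl)-2,4,6-trihydroxyphenyl]propan-1-one A8. The product would be the dienone 6-{[2,4,6-tris(benzyloxy)-3-butanoylphenyl]methyl}-3,5-dihydroxy-4,4-dimethyl-2-propanoylcyclohexa-2,5-dien-1-one A9, and hydrogenolysis would then give the target.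
- In favour: it follows the presumed biogenesis, uses a known reaction class (dearomative C-methylation of acylphloroglucinols), and ends with a neutral deprotection, with no BBr3 or AlCl3 acting on the finished skeleton. The end game is milder and the step count equal or lower, so on these points it is equal or better.
- Against: C-methylation competes with O-methylation and with methylation at the bridge-bearing carbon. The methoxide medium is exactly the medium in which methylene-bridged phloroglucinols exchange their halves. The unsymmetrical A8 must first be made by a selective cross-coupling of two different phloroglucinols.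
- Comparison: the chosen plan avoids all methylation selectivity, because the gem-dimethyl carbon comes from a building block, and the bridge is an ordinary saturated chain during every basic step. It pays with an unprecedented cascade and a harsher end game.

Key step: step 5

Remarks on the chemistry (assumptions and design choices):
- Ring B of 16, 18 and 19 is written as one enol tautomer of the 2-acylcyclohexane-1,3,5-trione. The tautomers equilibrate and none has a stereocentre.
- The skeleton of the key-step precursor 9 is kept; the atom balance is 9 (C17H24O6) + 14 (C5H6O2) = 16 (C21H26O7) + CH4O. The design changes are threefold. Acid 5 is activated as an imidazolide, since an acid chloride could acylate the very electron-rich arene. The methyl ethers are kept because they survive both the hydride base at 110 °C and AlCl3. Three equivalents of NaH are used so that the Dieckmann closure starts from the dianion.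
- Crude 18 may contain material that has lost an ortho methyl group; it is carried into step 7, which removes all three.

## Route

Step 1
Reactants: 1 2,4,6-trimethoxybenzaldehyde; 2 malonic acid (propanedioic acid)
Product: 4 (E)-3-(2,4,6-trimethoxyphenyl)prop-2-enoic acid, via arylidenemalonic acid 3 (not isolated)
Conditions: pyridine, piperidine (cat.), 100 °C; then cold aq. HCl
Reagents that add atoms: none
Why: Doebner modification of the Knoevenagel condensation: piperidine-catalysed condensation of 1 with 2 gives 3, which loses CO2 in hot pyridine; the E alkene should result because it is the conjugated, thermodynamically favoured isomer.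

Step 2
Reactants: 4 (E)-3-(2,4,6-trimethoxyphenyl)prop-2-enoic acid
Product: 5 3-(2,4,6-trimethoxyphenyl)propanoic acid
Conditions: H2 (1 atm), Pd/C (10% Pd on carbon), MeOH, rt
Reagents that add atoms: none
Why: Heterogeneous catalytic hydrogenation of a conjugated C=C bond; the arene, the aryl ethers and the acid are inert at one atmosphere and room temperature.

Step 3
Reactants: 5 3-(2,4,6-trimethoxyphenyl)propanoic acid; 6 methyl 2-methylpropanoate (methyl isobutyrate)
Product: 9 methyl 2,2-dimethyl-3-oxo-5-(2,4,6-trimethoxyphenyl)pentanoate, via acyl imidazolide 7 (not isolated), via lithium ester enolate 8 (not isolated)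
Conditions: 5, 1,1'-carbonyldiimidazole (1.1 equiv), THF, rt; separately 6 (3.2 equiv), LiN(i-Pr)2 (3.2 equiv), THF, −78 °C; add 7 to 8, −78 → −40 °C; aq. NH4Cl
Reagents that add atoms: none
Why: Crossed Claisen acylation of an ester enolate by an acyl imidazolide: the fully substituted enolate 8 attacks 7 and imidazolide leaves; 9 has no proton between its carbonyl groups, so the two extra equivalents of 8 cover the NH of the liberated imidazole and the α-CH2 of the new ketone.

Step 4
Reactants: 10 2,2,6-trimethyl-4H-1,3-dioxin-4-one
Product: 12 6-ethyl-2,2-dimethyl-4H-1,3-dioxin-4-one, via lithium dienolate 11 (not isolated)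
Conditions: LiN(i-Pr)2 (1.05 equiv), THF, −78 °C; MeI (1.5 equiv), DMPU, −78 → −30 °C; aq. NH4Cl
Reagents that add atoms: iodomethane, CI
Why: Vinylogous enolate alkylation: the amide base removes a proton from the 6-methyl group to give the extended dienolate 11, which in the presence of the polar co-solvent is methylated at the exocyclic γ-carbon, a known way to 6-alkyl dioxinones; low temperature and only a slight excess of base limit a second methylation.

Step 5
Reactants: 9 methyl 2,2-dimethyl-3-oxo-5-(2,4,6-trimethoxyphenyl)pentanoate; 12 6-ethyl-2,2-dimethyl-4H-1,3-dioxin-4-one
Product: 16 3,5-dihydroxy-4,4-dimethyl-2-propanoyl-6-[(2,4,6-trimethoxyphenyl)methyl]cyclohexa-2,5-dien-1-one, via keto ester sodium enolate 13 (not isolated), via propanoylketene 14 (not isolated), via triketo ester 15 (not isolated)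
Conditions: 9, NaH (3 equiv), toluene, 60 °C; then 12 (1.5 equiv) added over 2 h at 110 °C, then 110 °C; aq. HCl
Reagents that add atoms: none
Why: Proposed new method: NaH converts 9 irreversibly into enolate 13 with hydrogen as the only by-product, so nothing protic is left to intercept the ketene, and at 110 °C 12 loses acetone by retro-[4+2] to give 14, whose ketene carbon is attacked by C6 of 13. Proton transfer places the charge on the doubly activated C2 of 15, the excess hydride raises this enolate to the dianion, and C2 then attacks the ester in a 6-exo-trig Dieckmann closure that expels methoxide and forms ring B. The closest known reaction types are the C-acylation of enolates and enol ethers by acylketenes released from 1,3-dioxin-4-ones and the Dieckmann cyclisation of 3,5,7-triketo esters to 2-acylcyclohexane-1,3,5-triones; what is new is their union in one flask on a simple ketone enolate. No stereocentre is formed. Regioselectivity rests on the quaternary C4: C6 is the only enolisable carbon of 9, and C2 is the only carbanion of 15 that can reach the ester through a six-membered transition state. C- over O-acylation should be favoured by the tight sodium ion pair in toluene, and an O-acylated enol ester would still pass its acyl group to carbon under the basic conditions. Deprotonation of the product to its delocalised dianion makes the closure irreversible and should draw any lactone formed by O-attack on the ester back into the same product through methoxide. Slow addition of 12 keeps the ketene concentration low, which curbs its dimerisation and a second acylation.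

Step 6
Reactants: 16 3,5-dihydroxy-4,4-dimethyl-2-propanoyl-6-[(2,4,6-trimethoxyphenyl)methyl]cyclohexa-2,5-dien-1-one; 17 butanoyl chloride
Product: 18 6-[(3-butanoyl-2,4,6-trimethoxyphenyl)methyl]-3,5-dihydroxy-4,4-dimethyl-2-propanoylcyclohexa-2,5-dien-1-one
Conditions: AlCl3 (3.5 equiv), CH2Cl2, −10 → 0 °C; ice, aq. HCl
Reagents that add atoms: none
Why: Friedel–Crafts acylation: the trialkoxyarene of ring A is strongly activated and its two free carbons are equivalent, so one ketone should result and the acyl group then deactivates the ring; ring B has no free carbon and is held as an aluminium chelate, and any enol ester formed on it or any ortho ether cleaved by AlCl3 is of no consequence because step 7 removes both.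

Step 7
Reactants: 18 6-[(3-butanoyl-2,4,6-trimethoxyphenyl)methyl]-3,5-dihydroxy-4,4-dimethyl-2-propanoylcyclohexa-2,5-dien-1-one
Product: 19 6-[(3-butanoyl-2,4,6-trihydroxyphenyl)methyl]-3,5-dihydroxy-4,4-dimethyl-2-propanoylcyclohexa-2,5-dien-1-one (CNP0330971.0)
Conditions: BBr3 (8 equiv), CH2Cl2, −78 °C → rt; MeOH, then H2O
Reagents that add atoms: none
Why: Lewis-acid cleavage of aryl methyl ethers: BBr3 coordinates each ether oxygen and bromide removes the methyl group by SN2; the two ethers ortho to the ketone are assisted by chelation and the third should follow on warming, while ring B, which has no ether, is tolerated as a boron chelate that methanol and water break up on work-up.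

## Compound list

1 | 2,4,6-trimethoxybenzaldehyde | COc1cc(OC)c(C=O)c(OC)c1 | starting material
2 | malonic acid (propanedioic acid) | OC(=O)CC(=O)O | starting material
3 | 2-[(2,4,6-trimethoxyphenyl)methylidene]propanedioic acid | COc1cc(OC)c(C=C(C(=O)O)C(=O)O)c(OC)c1 | intermediate
4 | (E)-3-(2,4,6-trimethoxyphenyl)prop-2-enoic acid | COc1cc(OC)c(/C=C/C(=O)O)c(OC)c1 | intermediate
5 | 3-(2,4,6-trimethoxyphenyl)propanoic acid | COc1cc(OC)c(CCC(=O)O)c(OC)c1 | intermediate
6 | methyl 2-methylpropanoate (methyl isobutyrate) | COC(=O)C(C)C | starting material
7 | 1-(1H-imidazol-1-yl)-3-(2,4,6-trimethoxyphenyl)propan-1-one | COc1cc(OC)c(CCC(=O)n2ccnc2)c(OC)c1 | intermediate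
8 | lithium 1-methoxy-2-methylprop-1-en-1-olate | [Li+].COC([O-])=C(C)C | intermediate
9 | methyl 2,2-dimethyl-3-oxo-5-(2,4,6-trimethoxyphenyl)pentanoate | COC(=O)C(C)(C)C(=O)CCc1c(OC)cc(OC)cc1OC | intermediate
10 | 2,2,6-trimethyl-4H-1,3-dioxin-4-one | CC1=CC(=O)OC(C)(C)O1 | starting material
11 | lithium 2,2-dimethyl-6-methylidene-6H-1,3-dioxin-4-olate | [Li+].C=C1C=C([O-])OC(C)(C)O1 | intermediate
12 | 6-ethyl-2,2-dimethyl-4H-1,3-dioxin-4-one | CCC1=CC(=O)OC(C)(C)O1 | intermediate
13 | sodium 5-methoxy-4,4-dimethyl-5-oxo-1-(2,4,6-trimethoxyphenyl)pent-2-en-3-olate | [Na+].COC(=O)C(C)(C)C([O-])=CCc1c(OC)cc(OC)cc1OC | intermediate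
14 | pent-1-ene-1,3-dione (propanoylketene) | CCC(=O)C=C=O | intermediate
15 | methyl 2,2-dimethyl-3,5,7-trioxo-4-[(2,4,6-trimethoxyphenyl)methyl]nonanoate (present as its sodium enolate) | CCC(=O)CC(=O)C(Cc1c(OC)cc(OC)cc1OC)C(=O)C(C)(C)C(=O)OC | intermediate
16 | 3,5-dihydroxy-4,4-dimethyl-2-propanoyl-6-[(2,4,6-trimethoxyphenyl)methyl]cyclohexa-2,5-dien-1-one | COc1cc(OC)c(CC2=C(O)C(C)(C)C(O)=C(C(=O)CC)C2=O)c(OC)c1 | intermediate
17 | butanoyl chloride | CCCC(=O)Cl | starting material
18 | 6-[(3-butanoyl-2,4,6-trimethoxyphenyl)methyl]-3,5-dihydroxy-4,4-dimethyl-2-propanoylcyclohexa-2,5-dien-1-one | CCCC(=O)c1c(OC)cc(OC)c(CC2=C(O)C(C)(C)C(O)=C(C(=O)CC)C2=O)c1OC | intermediate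
19 | 6-[(3-butanoyl-2,4,6-trihydroxyphenyl)methyl]-3,5-dihydroxy-4,4-dimethyl-2-propanoylcyclohexa-2,5-dien-1-one | CCCC(=O)c1c(O)cc(O)c(CC2=C(O)C(C)(C)C(O)=C(C(=O)CC)C2=O)c1O | target

## Step count and least certain steps

Total: 7 steps. Longest linear sequence: 6 steps (1, 2, 3, 5, 6, 7); step 4 is a one-step branch that supplies 12.

Step 5 (key step, proposed new method).
- What may go wrong: incomplete or slow enolisation by the heterogeneous hydride, leaving ketone and enolate side by side (self-condensation). O-acylation of the enolate by the ketene. Proton transfer from the acidic first adduct to unreacted enolate. Dimerisation of the ketene. Capture of the ketene, or retro-Claisen cleavage of unreacted 9, by the methoxide that the closure releases. A slow closure at the hindered ester, so that the open chain lactonises or dehydrates on acidic work-up.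
- Fallback (known reactions only), from 9 back to 16: soft enolisation of 9 (MgBr2·OEt2, i-Pr2NEt, CH2Cl2) and C-acetylation with 1-acetylbenzotriazole should give methyl 2,2-dimethyl-3,5-dioxo-4-[(2,4,6-trimethoxyphenyl)methyl]hexanoate F1. NaOMe in refluxing MeOH should close it, by Dieckmann attack of the terminal methyl carbanion on the ester, to 4,4-dimethyl-6-[(2,4,6-trimethoxyphenyl)methyl]cyclohexane-1,3,5-trione F2. Propanoyl chloride and Et3N should give the enol ester 5-hydroxy-4,4-dimethyl-3-oxo-6-[(2,4,6-trimethoxyphenyl)methyl]cyclohexa-1,5-dien-1-yl propanoate F3 (one of the possible enol esters), and catalytic DMAP should shift the acyl group from oxygen to the free ring carbon C2, giving 16. The ring is then built before the acyl side chain, at the cost of two more steps.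

Step 4.
- What may go wrong: methylation at the α-carbon instead of the γ-carbon, a second methylation of the product, and addition of the dienolate to dioxinone that has not yet been deprotonated.
- Fallback, from 10 back to 12: heating 10 with tert-butanol (xylene, 140 °C) should give tert-butyl 3-oxobutanoate F4 with loss of acetone. Formation of the dianion (NaH, then n-BuLi, THF, 0 °C) and addition of iodomethane should methylate only the terminal carbon, giving tert-butyl 3-oxopentanoate F5. Acetone, Ac2O and catalytic H2SO4 should then convert F5 into 12. The regiochemistry is then fixed by the dianion rather than by the selectivity of a dienolate.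

Step 6.
- What may go wrong: O-acylation of the ring B enols that consumes the acid chloride, sequestration of the Lewis acid by the triketone, and acid-induced scission or exchange at the benzylic bridge.
- Fallback, from 16 back to 18: a Houben–Hoesch reaction with butanenitrile (ZnCl2, dry HCl, Et2O, 0 °C) should give the ketiminium chloride F6 (18 with C=NH2+ Cl− in place of the butanoyl C=O), and warm water should hydrolyse it to 18. The electrophile is a nitrilium ion, so no acyl chloride is present to acylate the enol oxygens.

Step 7.
- What may go wrong: incomplete cleavage of the ether para to the ketone once ring A is deactivated as a boron chelate, and acid-promoted cleavage of the bridge during the long exposure needed for that last ether.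
- Fallback, from 16 back to 19 (replacing steps 6 and 7): BBr3 (CH2Cl2, −78 °C → rt) on 16, whose three ethers sit on an arene without a chelating ketone, should give 3,5-dihydroxy-4,4-dimethyl-2-propanoyl-6-[(2,4,6-trihydroxyphenyl)methyl]cyclohexa-2,5-dien-1-one F7. C-acylation of the free triphenol with 17 and AlCl3 in CH2Cl2–PhNO2 should then give 19. The order of deprotection and acylation is reversed.

## Further compounds

F1 | step 5 | methyl 2,2-dimethyl-3,5-dioxo-4-[(2,4,6-trimethoxyphenyl)methyl]hexanoate | CC(=O)C(Cc1c(OC)cc(OC)cc1OC)C(=O)C(C)(C)C(=O)OC
F2 | step 5 | 4,4-dimethyl-6-[(2,4,6-trimethoxyphenyl)methyl]cyclohexane-1,3,5-trione | COc1cc(OC)c(CC2C(=O)CC(=O)C(C)(C)C2=O)c(OC)c1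
F3 | step 5 | 5-hydroxy-4,4-dimethyl-3-oxo-6-[(2,4,6-trimethoxyphenyl)methyl]cyclohexa-1,5-dien-1-yl propanoate | CCC(=O)OC1=CC(=O)C(C)(C)C(O)=C1Cc1c(OC)cc(OC)cc1OC
F4 | step 4 | tert-butyl 3-oxobutanoate | CC(=O)CC(=O)OC(C)(C)C
F5 | step 4 | tert-butyl 3-oxopentanoate | CCC(=O)CC(=O)OC(C)(C)C
F6 | step 6 | 1-{3-[(2,4-dihydroxy-3,3-dimethyl-6-oxo-5-propanoylcyclohexa-1,4-dien-1-yl)methyl]-2,4,6-trimethoxyphenyl}butan-1-iminium chloride | CCCC(=[NH2+])c1c(OC)cc(OC)c(CC2=C(O)C(C)(C)C(O)=C(C(=O)CC)C2=O)c1OC.[Cl-]
F7 | step 7 | 3,5-dihydroxy-4,4-dimethyl-2-propanoyl-6-[(2,4,6-trihydroxyphenyl)methyl]cyclohexa-2,5-dien-1-one | CCC(=O)C1=C(O)C(C)(C)C(O)=C(Cc2c(O)cc(O)cc2O)C1=O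
A1 | alternative 1 | 3,5-dimethoxy-2-(trimethylsilyl)phenyl trifluoromethanesulfonate | COc1cc(OC)c([Si](C)(C)C)c(OS(=O)(=O)C(F)(F)F)c1
A2 | alternative 1 | N-hydroxybutanimidoyl chloride | CCCC(Cl)=NO
A3 | alternative 1 | 4,6-dimethoxy-3-propyl-1,2-benzisoxazole | CCCc1noc2cc(OC)cc(OC)c12
A4 | alternative 1 | 1-(2-hydroxy-4,6-dimethoxyphenyl)butan-1-one | CCCC(=O)c1c(O)cc(OC)cc1OC
A5 | alternative 2 | 3-ethoxy-4,4-dimethylcyclobut-2-en-1-one | CCOC1=CC(=O)C1(C)C
A6 | alternative 2 | triisopropyl{[3-(2,4,6-trimethoxyphenyl)prop-1-yn-1-yl]oxy}silane | COc1cc(OC)c(CC#CO[Si](C(C)C)(C(C)C)C(C)C)c(OC)c1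
A7 | alternative 2 | 5-ethoxy-6,6-dimethyl-3-(triisopropylsilyloxy)-2-(2,4,6-trimethoxybenzyl)cyclohexa-2,4-dien-1-one | CCOC1=CC(O[Si](C(C)C)(C(C)C)C(C)C)=C(Cc2c(OC)cc(OC)cc2OC)C(=O)C1(C)C
A8 | alternative 3 | 1-[3-({2,4,6-tris(benzyloxy)-3-butanoylphenyl}methyl)-2,4,6-trihydroxyphenyl]propan-1-one | CCCC(=O)c1c(OCc2ccccc2)cc(OCc2ccccc2)c(Cc2c(O)cc(O)c(C(=O)CC)c2O)c1OCc1ccccc1
A9 | alternative 3 | 6-{[2,4,6-tris(benzyloxy)-3-butanoylphenyl]methyl}-3,5-dihydroxy-4,4-dimethyl-2-propanoylcyclohexa-2,5-dien-1-one | CCCC(=O)c1c(OCc2ccccc2)cc(OCc2ccccc2)c(CC2=C(O)C(C)(C)C(O)=C(C(=O)CC)C2=O)c1OCc1ccccc1
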